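The data were generated by integration on assumed constants; noise was put on by code.

If a catalyst dies on meeting its own substrate, percent yield at high charge, with catalyst charge and temperature fixed, should fall with the square of the charge, and one stalled run can show where that fall begins.

the same everywhere: free catalyst 0.40 mM

| run | starting material | second substrate | temperature | remark | time |
|---|---|---|---|---|---|
| red | 6.6 mM | 20 mM | 20 °C | run made earlier |  |
| ochre | 96 mM | 20 mM | 31 °C | run made earlier |  |
| ash | 80 mM | 20.0 mM | 25 °C |  | 6.0 min |
| alder | 10 mM | 20.0 mM | 25 °C |  | 6.0 min |
| maple | 5.0 mM | 20.0 mM | 25 °C |  | 6.0 min |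
| elm | 20 mM | 20.0 mM | 25 °C |  | 6.0 min |
| larch | 40 mM | 20.0 mM | 25 °C |  | 6.0 min |
| cedar | 12 mM | 20.0 mM | 25 °C |  | 6.0 min |

- red (time / min: target / %): 0.500: 15; 1.50: 42; 3.00: 74; 4.00: 82; 6.00: 94
- ochre (time / min: target / %): 1.33: 2; 2.50: 3; 4.00: 3; 5.00: 4; 6.00: 5

(each reading ± 1.5 percentage points)

1. the flasks by amount of target, in percent of the starting material charged, highest first, at 6.0 min (ash / alder / maple / elm / larch / cedar)
2. the amount of target, in percent of the starting material charged of the flask you put first, at 6.0 min
3. the amount of target, in percent of the starting material charged of the flask you put last, at 6.0 min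

What does ochre show? Target goes from 2 % to 5 %, with a scatter of 1.5 percentage points. I read that as a stall and take the middle reading, 3 %, as its height.

Couldn't that be a slow flask that is still running? Yes, the readings don't exclude it, so the stall is my wager.

What follows from the wager? Suppose each lost catalyst costs one extra molecule of starting material. Then the partition ratio, turnovers per catalyst lost, falls as one over c(starting material). At fixed catalyst charge and temperature, and while c(starting material) stays near its charge, target in mM falls the same way, and percent yield falls as the square of the charge.

Where is the zero of that scale? Yield by this rule equals (c*/c(starting material)) squared, and ochre's middle reading gives c* = 16.6 mM, the break loading: the charge at which the rule just allows whole conversion at this catalyst charge. That value is a reading and carries ochre's scatter.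

But ochre ran at 31 °C, not 25 °C? True, and red and ochre differ in both charge and temperature, so I leave it uncorrected.

Your reckoning? Red, charged below the break loading, read 94 % at its last reading, though at 20 °C, so I expect maple, alder and cedar to finish or nearly so, smallest charge first. Above the break loading, the rule gives elm 69.1 %, larch 17.3 % and ash 4.32 %.

The forecast gives maple > alder > cedar > elm > larch > ash, with 98 % and 4 %, holding that “excess starting material inhibits the catalyst”.

The flasks give maple > alder > cedar > elm > larch > ash, with maple at 98.0 %, elm at 65.4 %, larch at 13.6 % and ash at 3.20 %.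

    starting material + free catalyst ⇌ catalyst intermediate A (K = 73.0 L mol⁻¹, k = 78.0 L mol⁻¹ s⁻¹, Ea = 39.0 kJ mol⁻¹, ΔH = −27.0 kJ mol⁻¹)
    catalyst intermediate A → free catalyst + target (k = 0.950 s⁻¹, Ea = 72.0 kJ mol⁻¹)
    second substrate + free catalyst ⇌ catalyst intermediate B (K = 9900 L mol⁻¹, k = 170 L mol⁻¹ s⁻¹, Ea = 46.0 kJ mol⁻¹, ΔH = −11.0 kJ mol⁻¹)
    catalyst intermediate B → free catalyst + second product (k = 3.20 s⁻¹, Ea = 67.0 kJ mol⁻¹)
    starting material + catalyst intermediate A → spent catalyst (k = 1.90 L mol⁻¹ s⁻¹, Ea = 56.0 kJ mol⁻¹)
    (constants at 25 °C)

Ash's result gives a break loading of 14.3 mM, against 16.6 mM from ochre, and ash stands at 3.20 % at 60.0 min with spent catalyst at 100 %. The neighbour flask is ash with 32 mM of starting material, still above the break loading. The square rule gives it 26.9 % with ochre's value and 20.0 % with ash's. In that neighbour, spent catalyst reaches 99.9 % at 6.00 min, 75 % of the starting material remains unbound, and target stands at 22.4 %.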